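**Plan**
- Retrosynthesis: the C1–O and C4'–O protecting groups and a temporary C8' oxygen go first. Ring D is then cut at C5'–C6', C7'–C8' and C8'–C8a' (chromium carbene benzannulation with trimethylsilylacetylene, C8' coming from CO). C4a'–C5' is cut to an aryl bromide and Cr(CO)6, and C4–C1' to the C4 benzylic bromide of 5-methoxy-1-tetralone and an arylzinc from 4-iodophenol.
- Enabling feature: ring D (C4a', C5', C6', C7', C8', C8a') carries only the C5' methoxy, and C5' is bonded to C4a' of ring C, exactly where the carbene carbon of an aryl(methoxy)carbene ends up. The C4' oxygen occupies the other ortho carbon of ring C, so C8a' is the only site of closure.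
- Forward: rings A/B (the tetralone) are joined to ring C at C4, the C1 ketone is reduced and silylated, the carbene is installed on ring C, ring D is annulated, and the C7' silicon, the C8' oxygen and the protecting groups are removed.
- Stereochemistry: C4 (S) comes from a chiral nickel–pybox catalyst in an enantioconvergent Negishi arylation. C1 (S, cis to the aryl group) comes from Ru–TsDPEN transfer hydrogenation, reinforced by the pseudoaxial C4 aryl group. Neither centre is touched afterwards.

Key step: step 8

Remark on numbering: tetralin C1 (carbinol), C4 (bears the naphthyl), C5 (OMe); naphthyl C1' (bonded to C4), C4' (OH), C5' (OMe); ring A = anisole ring of the tetralin, ring B = its saturated ring, ring C = C1'–C4'/C4a'/C8a', ring D = C4a'/C5'–C8'/C8a'. The target SMILES corresponds to 1S,4S, the cis diastereomer.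
Remark (assumption): which antipode of the i-Pr-pybox ligand gives 4S cannot be deduced safely by analogy; it is to be fixed in a first small run, and both antipodes are commercial.
Remark on protecting groups: C4'–O is carried as a benzyl ether and C1–O as a triisopropylsilyl ether, chosen for its resistance to t-BuLi, TFA and hot formate.

Step 1
Reactants: 1 4-iodophenol
Product: 2 2-bromo-4-iodophenol
Conditions: NBS (1.0 equiv), i-Pr2NH (10 mol %), CH2Cl2, 0 °C to rt
Reagents that add atoms: N-bromosuccinimide, O=C1CCC(=O)N1Br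
Why: Amine-catalysed electrophilic ortho-bromination of a phenol; the para position is occupied by iodine, so one equivalent of NBS should brominate a single ortho carbon.

Step 2
Reactants: 2 2-bromo-4-iodophenol
Product: 3 1-(benzyloxy)-2-bromo-4-iodobenzene
Conditions: BnBr, K2CO3, DMF, rt
Reagents that add atoms: benzyl bromide, BrCc1ccccc1
Why: Williamson ether synthesis; the phenoxide formed by K2CO3 is alkylated on oxygen by the benzylic bromide.

Step 3
Reactants: 4 5-methoxy-1-tetralone
Product: 5 racemic 4-bromo-5-methoxy-3,4-dihydronaphthalen-1(2H)-one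
Conditions: NBS (1.05 equiv), AIBN (5 mol %), PhCF3, 80 °C; filtered and used at once
Reagents that add atoms: N-bromosuccinimide, O=C1CCC(=O)N1Br
Why: Wohl–Ziegler radical bromination; C4–H is the only benzylic C–H and its radical is stabilised by ring A, whereas abstraction of the electron-poor C2–H next to the carbonyl by a bromine atom is polarity-mismatched.

Step 4
Reactants: 3 1-(benzyloxy)-2-bromo-4-iodobenzene; 5 racemic 4-bromo-5-methoxy-3,4-dihydronaphthalen-1(2H)-one
Product: 7 (4S)-4-[4-(benzyloxy)-3-bromophenyl]-5-methoxy-3,4-dihydronaphthalen-1(2H)-one, via arylzinc iodide 6 (not isolated)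
Conditions: 3, Zn dust, LiCl, THF, 50 °C; then 5, NiCl2(dme) (10 mol %), i-Pr-pybox (13 mol %, antipode giving 4S), glyme/THF, –20 °C
Reagents that add atoms: none
Why: Nickel-catalysed enantioconvergent Negishi arylation of a racemic secondary benzylic bromide: halogen abstraction by the low-valent nickel–pybox species turns both antipodes of 5 into the same planar C4 benzylic radical, which the chiral aryl–nickel complex captures and releases by reductive elimination with the C4 configuration fixed by the ligand, while the ketone and the electron-rich ortho-alkoxy aryl bromide should be spectators at –20 °C.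

Step 5
Reactants: 7 (4S)-4-[4-(benzyloxy)-3-bromophenyl]-5-methoxy-3,4-dihydronaphthalen-1(2H)-one
Product: 8 (1S,4S)-4-[4-(benzyloxy)-3-bromophenyl]-5-methoxy-1,2,3,4-tetrahydronaphthalen-1-ol (cis)
Conditions: RuCl(p-cymene)[(S,S)-TsDPEN] (2 mol %), HCO2H/Et3N (5:2), DMF, 35 °C
Reagents that add atoms: none
Why: Noyori asymmetric transfer hydrogenation of an aryl ketone: the (S,S) catalyst, which converts 1-tetralone into (S)-1-tetralol, should deliver hydride to the C1 face anti to the C4 aryl group (held pseudoaxial by the peri C5 methoxy), so catalyst and substrate preferences coincide to give the 1S cis alcohol, and any 4R ketone carried over from step 4 would emerge as a separable trans diastereomer.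

Step 6
Reactants: 8 (1S,4S)-4-[4-(benzyloxy)-3-bromophenyl]-5-methoxy-1,2,3,4-tetrahydronaphthalen-1-ol
Product: 9 {[(1S,4S)-4-[4-(benzyloxy)-3-bromophenyl]-5-methoxy-1,2,3,4-tetrahydronaphthalen-1-yl]oxy}triisopropylsilane
Conditions: TIPSOTf, 2,6-lutidine, CH2Cl2, 0 °C
Reagents that add atoms: triisopropylsilyl trifluoromethanesulfonate, CC(C)[Si](OS(=O)(=O)C(F)(F)F)(C(C)C)C(C)C
Why: O-silylation of a secondary alcohol with a silyl triflate and a hindered pyridine base, which proceeds with retention at C1 because only the O–H bond reacts.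

Step 7
Reactants: 9 {[(1S,4S)-4-[4-(benzyloxy)-3-bromophenyl]-5-methoxy-1,2,3,4-tetrahydronaphthalen-1-yl]oxy}triisopropylsilane; 10 chromium hexacarbonyl Cr(CO)6
Product: 13 (CO)5Cr=C(OMe)Ar carbene complex [Ar = 2-(benzyloxy)-5-{(1S,4S)-8-methoxy-4-[(triisopropylsilyl)oxy]-1,2,3,4-tetrahydronaphthalen-1-yl}phenyl], via aryllithium 11 (not isolated), via lithium acylchromate 12 (not isolated)
Conditions: t-BuLi (2.1 equiv), Et2O, –78 °C; Cr(CO)6, Et2O, –78 to 0 °C; then Me3OBF4, CH2Cl2, 0 °C to rt
Reagents that add atoms: trimethyloxonium tetrafluoroborate, C[O+](C)C.F[B-](F)(F)F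
Why: Fischer carbene synthesis: bromine–lithium exchange at –78 °C, faster than deprotonation at the OCH2Ph or C4–H positions, gives the aryllithium, which adds to a CO ligand of Cr(CO)6, and O-methylation of the resulting acylchromate by the oxonium salt gives the methoxycarbene while the ethers and the silyl ether stay inert.

Step 8
Reactants: 13 (CO)5Cr=C(OMe)Ar carbene complex; 14 trimethylsilylacetylene
Product: 16 5-(benzyloxy)-4-methoxy-8-{(1S,4S)-8-methoxy-4-[(triisopropylsilyl)oxy]-1,2,3,4-tetrahydronaphthalen-1-yl}-2-(trimethylsilyl)naphthalen-1-ol (C8'-OH/C7'-SiMe3 in target numbering), via Cr(CO)3 naphthol complex 15 (not isolated)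
Conditions: 14 (3 equiv), THF (0.1 M), 55 °C, sealed, Ar; then brief air exposure, rt
Reagents that add atoms: none
Why: Thermal loss of one CO from 13 opens a site for 14, which inserts into the Cr=C bond with its unsubstituted carbon bonding to the carbene carbon (C5'–C6') and the silylated carbon to chromium, and CO insertion (C7'–C8') then gives an η4-vinylketene. Ring D is closed by a six-electron electrocyclisation of this aryl-conjugated vinylketene onto C8a' (C8'–C8a'), and tautomerisation of the cyclohexadienone gives the naphthol as its Cr(CO)3 complex 15, which air releases as 16. The closest known reaction is the Dötz benzannulation of 2,5-disubstituted aryl(methoxy)carbene Cr(CO)5 complexes with silylalkynes used as acetylene equivalents. No stereocentre is created, and the neutral conditions leave C1 and C4 untouched. The one selectivity that matters is the site of ring closure, and it is fixed because the other ortho carbon of ring C carries the benzyloxy group; the alkyne orientation (silicon next to the new hydroxyl) is of no consequence since silicon is removed in step 9. Phenol formation over the indene and cyclobutenone channels should be favoured by chromium, the methoxycarbene, an ethereal solvent and a high alkyne concentration.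

Step 9
Reactants: 16 the C8'-hydroxy C7'-trimethylsilyl naphthalene
Product: 17 5-(benzyloxy)-4-methoxy-8-{(1S,4S)-8-methoxy-4-[(triisopropylsilyl)oxy]-1,2,3,4-tetrahydronaphthalen-1-yl}naphthalen-1-ol
Conditions: TFA (3 equiv), CH2Cl2, 0 °C, Ar
Reagents that add atoms: none
Why: Ipso-protodesilylation (electrophilic aromatic substitution) at C7', activated by the ortho hydroxyl; an O-silylated isomer, should a 1,3-silyl shift intervene in step 8, would be cleaved to the same naphthol, and the triisopropylsilyl and benzyl ethers should survive brief cold TFA.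

Step 10
Reactants: 17 the C8' naphthol
Product: 18 5-(benzyloxy)-4-methoxy-8-{(1S,4S)-8-methoxy-4-[(triisopropylsilyl)oxy]-1,2,3,4-tetrahydronaphthalen-1-yl}naphthalen-1-yl trifluoromethanesulfonate
Conditions: Tf2O, pyridine, CH2Cl2, –20 to 0 °C
Reagents that add atoms: trifluoromethanesulfonic anhydride, O=S(=O)(OS(=O)(=O)C(F)(F)F)C(F)(F)F
Why: O-sulfonylation (triflation) of the only free hydroxyl, which also removes the oxidation-prone hydroquinone monoether character of ring D.

Step 11
Reactants: 18 the C8' triflate
Product: 19 {[(1S,4S)-4-[4-(benzyloxy)-5-methoxynaphthalen-1-yl]-5-methoxy-1,2,3,4-tetrahydronaphthalen-1-yl]oxy}triisopropylsilane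
Conditions: Pd(OAc)2 (10 mol %), 1,1'-bis(diphenylphosphino)ferrocene (12 mol %), HCO2H, Et3N, DMF, 80 °C
Reagents that add atoms: none
Why: Palladium-catalysed formate reduction of an aryl triflate: oxidative addition of zerovalent palladium into C8'–OTf, formate exchange, decarboxylation to the aryl palladium hydride and reductive elimination, with a wide-bite-angle bisphosphine chosen for the peri-hindered site.

Step 12
Reactants: 19 the benzyl and triisopropylsilyl protected target
Product: 20 8-methoxy-4-{(1S,4S)-8-methoxy-4-[(triisopropylsilyl)oxy]-1,2,3,4-tetrahydronaphthalen-1-yl}naphthalen-1-ol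
Conditions: H2 (1 atm), 10% Pd/C, EtOAc, rt
Reagents that add atoms: none
Why: Hydrogenolysis of an aryl benzyl ether under neutral conditions, with the benzylic C1–O bond kept as a silyl ether so that it should resist reduction.

Step 13
Reactants: 20 the C1 triisopropylsilyl ether of the target
Product: 21 (1S,4S)-4-(4-hydroxy-5-methoxynaphthalen-1-yl)-5-methoxy-1,2,3,4-tetrahydronaphthalen-1-ol
Conditions: Bu4NF, AcOH, THF, rt to 40 °C, Ar
Reagents that add atoms: none
Why: Fluoride-mediated desilylation of the secondary silyl ether, buffered with acetic acid so that the naphthol is not held as an oxidation-prone naphtholate and C1 is not exposed to acid or base.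

**Compound list**
1 | 4-iodophenol | Oc1ccc(I)cc1 | starting material
2 | 2-bromo-4-iodophenol | Oc1ccc(I)cc1Br | intermediate
3 | 1-(benzyloxy)-2-bromo-4-iodobenzene | Brc1cc(I)ccc1OCc1ccccc1 | intermediate
4 | 5-methoxy-1-tetralone | COc1cccc2c1CCCC2=O | starting material
5 | racemic 4-bromo-5-methoxy-3,4-dihydronaphthalen-1(2H)-one | COc1cccc2c1C(Br)CCC2=O | intermediate
6 | [4-(benzyloxy)-3-bromophenyl]zinc iodide ArZnI, LiCl adduct in THF (not isolated) | Brc1cc([Zn]I)ccc1OCc1ccccc1 | intermediate
7 | (4S)-4-[4-(benzyloxy)-3-bromophenyl]-5-methoxy-3,4-dihydronaphthalen-1(2H)-one | COc1cccc2c1[C@H](c1ccc(OCc3ccccc3)c(Br)c1)CCC2=O | intermediate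
8 | (1S,4S)-4-[4-(benzyloxy)-3-bromophenyl]-5-methoxy-1,2,3,4-tetrahydronaphthalen-1-ol (cis) | COc1cccc2c1[C@H](c1ccc(OCc3ccccc3)c(Br)c1)CC[C@@H]2O | intermediate
9 | triisopropylsilyl ether of 8 | COc1cccc2c1[C@H](c1ccc(OCc3ccccc3)c(Br)c1)CC[C@@H]2O[Si](C(C)C)(C(C)C)C(C)C | intermediate
10 | chromium hexacarbonyl Cr(CO)6 | O=C=[Cr](=C=O)(=C=O)(=C=O)(=C=O)=C=O | starting material
11 | aryllithium from 9, Li in place of Br (not isolated) | COc1cccc2c1[C@H](c1ccc(OCc3ccccc3)c([Li])c1)CC[C@@H]2O[Si](C(C)C)(C(C)C)C(C)C | intermediate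
12 | lithium acylpentacarbonylchromate Li[(CO)5Cr–C(O)Ar] (not isolated) | [Li+].COc1cccc2c1[C@H](c1ccc(OCc3ccccc3)c(c1)C([O-])=[Cr](=C=O)(=C=O)(=C=O)(=C=O)=C=O)CC[C@@H]2O[Si](C(C)C)(C(C)C)C(C)C | intermediate
13 | pentacarbonyl[aryl(methoxy)carbene]chromium (CO)5Cr=C(OMe)Ar, Ar = 2-(benzyloxy)-5-{(1S,4S)-8-methoxy-4-[(triisopropylsilyl)oxy]-1,2,3,4-tetrahydronaphthalen-1-yl}phenyl | COc1cccc2c1[C@H](c1ccc(OCc3ccccc3)c(c1)C(OC)=[Cr](=C=O)(=C=O)(=C=O)(=C=O)=C=O)CC[C@@H]2O[Si](C(C)C)(C(C)C)C(C)C | intermediate
14 | trimethylsilylacetylene | C#C[Si](C)(C)C | starting material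
15 | Cr(CO)3 η6 complex of naphthol 16, chromium on ring D, written as its two components (not isolated) | COc1cccc2c1[C@H](c1ccc(OCc4ccccc4)c3c(OC)cc([Si](C)(C)C)c(O)c13)CC[C@@H]2O[Si](C(C)C)(C(C)C)C(C)C.O=C=[Cr](=C=O)=C=O | intermediate
16 | 5-(benzyloxy)-4-methoxy-8-{(1S,4S)-8-methoxy-4-[(triisopropylsilyl)oxy]-1,2,3,4-tetrahydronaphthalen-1-yl}-2-(trimethylsilyl)naphthalen-1-ol | COc1cccc2c1[C@H](c1ccc(OCc4ccccc4)c3c(OC)cc([Si](C)(C)C)c(O)c13)CC[C@@H]2O[Si](C(C)C)(C(C)C)C(C)C | intermediate
17 | 5-(benzyloxy)-4-methoxy-8-{(1S,4S)-8-methoxy-4-[(triisopropylsilyl)oxy]-1,2,3,4-tetrahydronaphthalen-1-yl}naphthalen-1-ol | COc1cccc2c1[C@H](c1ccc(OCc4ccccc4)c3c(OC)ccc(O)c13)CC[C@@H]2O[Si](C(C)C)(C(C)C)C(C)C | intermediate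
18 | C8' trifluoromethanesulfonate of 17 | COc1cccc2c1[C@H](c1ccc(OCc4ccccc4)c3c(OC)ccc(OS(=O)(=O)C(F)(F)F)c13)CC[C@@H]2O[Si](C(C)C)(C(C)C)C(C)C | intermediate
19 | {[(1S,4S)-4-[4-(benzyloxy)-5-methoxynaphthalen-1-yl]-5-methoxy-1,2,3,4-tetrahydronaphthalen-1-yl]oxy}triisopropylsilane | COc1cccc2c1[C@H](c1ccc(OCc4ccccc4)c3c(OC)cccc13)CC[C@@H]2O[Si](C(C)C)(C(C)C)C(C)C | intermediate
20 | 8-methoxy-4-{(1S,4S)-8-methoxy-4-[(triisopropylsilyl)oxy]-1,2,3,4-tetrahydronaphthalen-1-yl}naphthalen-1-ol | COc1cccc2c1[C@H](c1ccc(O)c3c(OC)cccc13)CC[C@@H]2O[Si](C(C)C)(C(C)C)C(C)C | intermediate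
21 | (1S,4S)-4-(4-hydroxy-5-methoxynaphthalen-1-yl)-5-methoxy-1,2,3,4-tetrahydronaphthalen-1-ol | COc1cccc2c1[C@H](c1ccc(O)c3c(OC)cccc13)CC[C@@H]2O | target

**Step count**
Total: 13 steps. Longest linear sequence: 12 steps (steps 1, 2 and 4–13, from 4-iodophenol).

**Steps most likely to fail**

Step 4. Facial discrimination in the capture of the C4 radical may be poor because the peri C5 methoxy crowds the site, and bromide 5 may lose HBr towards the naphthol before it is captured. The fallback sets out from 5 and 6 and comes back at 8; it replaces asymmetric catalysis at C4 by resolution through the C1 centre. Compounds 5 and 6 would be coupled with an achiral, less encumbered catalyst (NiCl2(dme)/4,4'-di-tert-butyl-2,2'-bipyridine, THF/DMA, 0 °C) to give racemic 4-[4-(benzyloxy)-3-bromophenyl]-5-methoxy-3,4-dihydronaphthalen-1(2H)-one F1. Transfer hydrogenation of F1 with the same (S,S) ruthenium catalyst would convert the two C4 antipodes into the cis alcohol 8 and its trans diastereomer (1S,4R)-4-[4-(benzyloxy)-3-bromophenyl]-5-methoxy-1,2,3,4-tetrahydronaphthalen-1-ol F2. These would be separated by chromatography before silylation.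

Step 8. Closure of the vinylketene onto C8a', which lies between the carbene-bearing carbon and the carbon carrying the bulky tetralinyl group, may be slower than the indene, furan or cyclobutenone channels, and chelation of chromium by the benzyloxy oxygen may retard alkyne uptake. The fallback sets out from 9 and comes back at 17, bypassing steps 7–9 by an aryne cycloaddition. Bromide 9 would be treated with lithium 2,2,6,6-tetramethylpiperidide in THF at –78 °C in the presence of excess 2-methoxyfuran. Deprotonation at C8a', the only C–H ortho to bromine, and loss of LiBr would give the C4a'–C8a' aryne. Its [4+2] cycloaddition with the furan, oriented by the C4' alkoxy group so that the methoxy-bearing furan carbon bonds to C4a', would give the bridged ketal 5'-methoxy-5',8'-epoxy-5',8'-dihydronaphthalene F3 (mixture of bridgehead epimers). Mild acid (pyridinium p-toluenesulfonate, CH2Cl2) would open F3 to naphthol 17.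

Step 11. Oxidative addition into the C8' triflate, peri to the tetralinyl group and on an electron-rich ring, may be slow enough for triflate hydrolysis back to 17 or catalyst decomposition to take over. The fallback sets out from 17 and comes back at 20; it replaces the homogeneous reduction by hydrogenolysis of an activated aryl ether. Naphthol 17 would be converted with 5-chloro-1-phenyl-1H-tetrazole and K2CO3 in DMF into the 1-phenyl-1H-tetrazol-5-yl ether F4. Hydrogenation of F4 over 10% Pd/C (H2, EtOH/EtOAc, 40 °C) would cleave both the C8'–O bond and the benzyl ether, giving 20 directly.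

**Further compounds**
F1 | step 4 | racemic 4-[4-(benzyloxy)-3-bromophenyl]-5-methoxy-3,4-dihydronaphthalen-1(2H)-one | COc1cccc2c1C(c1ccc(OCc3ccccc3)c(Br)c1)CCC2=O
F2 | step 4 | (1S,4R)-4-[4-(benzyloxy)-3-bromophenyl]-5-methoxy-1,2,3,4-tetrahydronaphthalen-1-ol (trans) | COc1cccc2c1[C@@H](c1ccc(OCc3ccccc3)c(Br)c1)CC[C@@H]2O
F3 | step 8 | 4'-(benzyloxy)-5'-methoxy-5',8'-epoxy-5',8'-dihydronaphthalen-1'-yl tetralin triisopropylsilyl ether (bridgehead epimers) | COc1cccc2c1[C@H](c1ccc(OCc4ccccc4)c3c1C1C=CC3(OC)O1)CC[C@@H]2O[Si](C(C)C)(C(C)C)C(C)C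
F4 | step 11 | 1-phenyl-1H-tetrazol-5-yl ether of naphthol 17 | COc1cccc2c1[C@H](c1ccc(OCc4ccccc4)c3c(OC)ccc(Oc4nnnn4-c4ccccc4)c13)CC[C@@H]2O[Si](C(C)C)(C(C)C)C(C)C
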